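**Plan**

1. Locants: carbons are counted C1–C22 in the order they appear in the SMILES of 17. Ring A = hydroquinone; ring B = C6–C11–C22–C17–C16; ring C = cyclohexene C6–C11–C12–C13=C15–C16; ring D = 1,4-dione C6–C7(=O)–C8–C9–C10(=O)–C11; ring E = cyclopentanone C4–C5–C6–C7–C8.
2. Retrosynthesis: C11–C22 is cut first (enol to quinone), then C6–C11 and C15–C16 together (intramolecular [4+2]), then C6=C16 and C11=C12 (two aldol condensations), C8–C9 (enolate alkylation) and C2–C4 (conjugate addition).
3. Enabling feature: ring C is a cyclohexene fused to the 1,4-dione ring D across C6–C11, the bond joining the α-carbons of both ketones, so the chain C7–C8–C9–C10 serves as tether and both carbonyls activate the partners. The ring C double bond (C13=C15) lies one position from where a [4+2] leaves it (C12=C13), so C15 carries SiMe3 during the event and protodesilylation then shifts the double bond.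
4. Forward: ring E comes from cyclopentenone; rings D and C are closed together from this monocyclic ketone; ring B is closed last onto ring A, which is carried as a 2,5-dimethoxyphenyl group and unveiled as the quinone.
5. Stereochemistry: C4 from the rhodium/(S)-BINAP conjugate addition; C8 by trans alkylation; C6 by the bridging tether; C16 by suprafacial addition to the Z-arylidene ketone (aryl cis to C7=O); C11 by the closure of ring B.

Key step: step 8

Remark: the S configuration at C4 from (S)-BINAP in step 3 is assigned by analogy with rhodium-catalysed additions to 2-cyclopentenone; should the sense prove opposite, (R)-BINAP is to be used.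

**Route**

Step 1
Reactants: 1 3-(trimethylsilyl)prop-2-yn-1-ol
Product: 2 (E)-2-methyl-3-(trimethylsilyl)prop-2-en-1-ol
Conditions: MeMgCl (3 equiv), CuI (10 mol %), THF, −10 °C to rt; aq NH4Cl
Reagents that add atoms: methylmagnesium chloride, C[Mg]Cl
Why: Copper-catalysed anti-carbomagnesiation of a propargylic alcohol, in which the magnesium alkoxide directs methyl to C2 and holds magnesium at C3 in a five-membered chelate, so protonolysis should give the vinylsilane with silicon trans to CH2OH.

Step 2
Reactants: 2 (E)-2-methyl-3-(trimethylsilyl)prop-2-en-1-ol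
Product: 3 (E)-2-methyl-3-(trimethylsilyl)prop-2-enal
Conditions: MnO2 (10 equiv), CH2Cl2, rt
Reagents that add atoms: none
Why: MnO2 oxidation of an allylic alcohol to the enal, which should leave the vinylsilane and the double-bond geometry untouched.

Step 3
Reactants: 4 cyclopent-2-en-1-one
Product: 6 (2R,3S)-3-(prop-1-en-2-yl)-2-(prop-2-yn-1-yl)cyclopentan-1-one, via titanium enolate 5 (not isolated)
Conditions: CH2=C(Me)MgBr, ClTi(OiPr)3, THF, −78 to 20 °C; then 4, [Rh(OH)((S)-BINAP)]2 (1.5 mol %), 20 °C; then LiOiPr, propargyl bromide, 0 °C to rt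
Reagents that add atoms: isopropenylmagnesium bromide, CC(=C)[Mg]Br; propargyl bromide, C#CCBr
Why: Rhodium-catalysed asymmetric conjugate addition of an organotitanium reagent (aprotic Hayashi–Miyaura type) should set C4 under catalyst control, and the regiodefined titanium enolate, as its lithium titanate, should be alkylated at C8 anti to the isopropenyl group to give the trans ketone.

Step 4
Reactants: 6 (2R,3S)-3-(prop-1-en-2-yl)-2-(prop-2-yn-1-yl)cyclopentan-1-one; 7 2,5-dimethoxybenzaldehyde
Product: 8 (2R,3S,5E)-5-[(2,5-dimethoxyphenyl)methylidene]-3-(prop-1-en-2-yl)-2-(prop-2-yn-1-yl)cyclopentan-1-one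
Conditions: NaOH (aq), EtOH, 0 °C to rt
Reagents that add atoms: none
Why: Claisen–Schmidt condensation at the only α-methylene group (C6) should give the thermodynamic E-arylidene ketone, while the epimerisable C8 keeps the more stable trans arrangement.

Step 5
Reactants: 8 (2R,3S,5E)-5-[(2,5-dimethoxyphenyl)methylidene]-3-(prop-1-en-2-yl)-2-(prop-2-yn-1-yl)cyclopentan-1-one
Product: 9 (2R,3S,5E)-5-[(2,5-dimethoxyphenyl)methylidene]-2-(2-oxopropyl)-3-(prop-1-en-2-yl)cyclopentan-1-one
Conditions: Ph3PAuNTf2 (2 mol %), H2O (5 equiv), 1,4-dioxane, 60 °C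
Reagents that add atoms: water, O
Why: Gold-catalysed Markovnikov hydration of the terminal alkyne, assisted by the ring carbonyl, should give the methyl ketone under neutral conditions that spare the enone and the isopropenyl group.

Step 6
Reactants: 9 (2R,3S,5E)-5-[(2,5-dimethoxyphenyl)methylidene]-2-(2-oxopropyl)-3-(prop-1-en-2-yl)cyclopentan-1-one; 3 (E)-2-methyl-3-(trimethylsilyl)prop-2-enal
Product: 12 (2R,3S,5E)-5-[(2,5-dimethoxyphenyl)methylidene]-2-[(3E,5E)-5-methyl-2-oxo-6-(trimethylsilyl)hexa-3,5-dien-1-yl]-3-(prop-1-en-2-yl)cyclopentan-1-one, via lithium aldolate 10 (not isolated), via mesylate 11 (not isolated)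
Conditions: LiN(iPr)2, THF, −78 °C; 3 (added at once); then MsCl, Et3N, −78 to 0 °C; DBU, rt
Reagents that add atoms: none
Why: Crossed aldol condensation in which kinetic deprotonation at the methyl group (C11), 1,2-addition to enal 3 and E1cB elimination of the mesylate should give the E-enone and hence the (3E,5E)-dienone, the immediate addition of 3 forestalling attack of the enolate on the ring ketone.

Step 7
Reactants: 12 (5E)-trienone
Product: 13 (2R,3S,5Z)-5-[(2,5-dimethoxyphenyl)methylidene]-2-[(3E,5E)-5-methyl-2-oxo-6-(trimethylsilyl)hexa-3,5-dien-1-yl]-3-(prop-1-en-2-yl)cyclopentan-1-one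
Conditions: hν (405 nm LED), degassed MeCN, rt; chromatography in the dark, recovered 12 re-irradiated
Reagents that add atoms: none
Why: E-to-Z photoisomerisation of an α-arylidene ketone by selective excitation of the dimethoxybenzylidene chromophore, which absorbs at 405 nm whereas the silyl dienone does not, should give a photostationary mixture from which the Z isomer (aryl cis to C7=O) is separated.

Step 8
Reactants: 13 (5Z)-trienone
Product: 14 cycloadduct with rings C, D and E closed: a bicyclo[3.2.1]octane-3,8-dione (C7 and C10 ketones, exo isopropenyl at C4) fused across C6–C11 to a cyclohexene (C12=C13, methyl on C13) bearing SiMe3 at C15 and 2,5-dimethoxyphenyl at C16; aryl cis to C7, H at C11 cis to aryl, SiMe3 trans to aryl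
Conditions: toluene (5 mM, degassed), BHT (cat.), 110 °C, dark
Reagents that add atoms: none
Why: Thermal intramolecular [4+2] cycloaddition in which the silyl dienone (C11=C12–C13=C15) adds suprafacially across the arylidene double bond C6=C16 through the four-atom tether C7–C8–C9–C10, forming C6–C11 and C15–C16 in one concerted, asynchronous event. The closest known reaction type is the intramolecular Diels–Alder reaction of 1,7,9-decatrien-3-ones, whose tether carbonyl activates the dienophile, combined with the use of 1-silyl dienes that give allylsilane adducts. Ring D is closed in the tether (fused) mode as a six-membered ring bridging the 1,3-positions of the cyclopentanone (hence the bicyclo[3.2.1]octane-3,8-dione), and ring C is the cycloaddition ring itself. C6 is fixed by the tether, which reaches only the face of C6=C16 on the side of the C9 substituent; C16 follows from the Z geometry because suprafacial addition keeps the aryl group cis to C7; C11 and C15 are set by the E,E-diene and a transition state with the diene backbone over C5 and away from the twisted aryl group, and both are temporary (C15 loses silicon, C11 is re-formed through its enol). Regiochemistry is dictated by the tether and is electronically matched, since the diene terminus remote from the acyl group (C15) meets the enone β-carbon (C16), as in the "ortho" rule. The step needs the Z geometry to survive until cycloaddition, which the neutral, acid-free, nucleophile-free and dark conditions should secure.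

Step 9
Reactants: 14 cycloadduct (allylsilane)
Product: 15 desilylated diketone: same skeleton with C12 = CH2 and the ring C double bond at C13=C15; 2,5-dimethoxyphenyl at C16 cis to C7, H at C11 cis to aryl
Conditions: CF3CO2H (2 equiv), CH2Cl2, −20 °C
Reagents that add atoms: none
Why: Protodesilylation of an allylsilane with allylic transposition (SE2′), in which protonation at C12 gives the β-silyl tertiary cation at C13 and loss of the axial silyl group should place the double bond at C13=C15, faster than protonation of the isopropenyl group.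

Step 10
Reactants: 15 desilylated diketone
Product: 16 2-substituted 1,4-benzoquinone corresponding to 15 (quinone carbon C17 attached to C16)
Conditions: (NH4)2Ce(NO3)6 (2.5 equiv), MeCN/H2O, 0 °C
Reagents that add atoms: water, O
Why: Oxidative demethylation of the 1,4-dimethoxyarene to the quinone, a reaction that should tolerate the ketones and both alkenes at 0 °C.

Step 11
Reactants: 16 quinone
Product: 17 CNP0287617.1 (target)
Conditions: camphorsulfonic acid (20 mol %), CH2Cl2, rt, argon
Reagents that add atoms: none
Why: Acid-catalysed intramolecular Michael addition of the more substituted enol (C10=C11, formed by loss of the axial H at C11) to quinone carbon C22, closing the five-membered ring B, followed by tautomerisation to the hydroquinone; the aryl group on C16 reaches only one face of C11, which sets this centre, whereas the C9 enol would need a seven-membered ring and C8 is a bridgehead.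

**Compound list**

1 | 3-(trimethylsilyl)prop-2-yn-1-ol | C[Si](C)(C)C#CCO | starting material
2 | (E)-2-methyl-3-(trimethylsilyl)prop-2-en-1-ol | C[Si](C)(C)/C=C(C)/CO | intermediate
3 | (E)-2-methyl-3-(trimethylsilyl)prop-2-enal | C[Si](C)(C)/C=C(C)/C=O | intermediate
4 | cyclopent-2-en-1-one | O=C1C=CCC1 | starting material
5 | titanium enolate: triisopropoxytitanium enolate of (S)-3-(prop-1-en-2-yl)cyclopentanone, enolate double bond towards C8 | C=C(C)[C@H]1CCC(O[Ti](OC(C)C)(OC(C)C)OC(C)C)=C1 | intermediate
6 | (2R,3S)-3-(prop-1-en-2-yl)-2-(prop-2-yn-1-yl)cyclopentan-1-one | C=C(C)[C@H]1CCC(=O)[C@@H]1CC#C | intermediate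
7 | 2,5-dimethoxybenzaldehyde | COc1ccc(OC)c(C=O)c1 | starting material
8 | (2R,3S,5E)-5-[(2,5-dimethoxyphenyl)methylidene]-3-(prop-1-en-2-yl)-2-(prop-2-yn-1-yl)cyclopentan-1-one | C=C(C)[C@H]1C/C(=C\c2cc(OC)ccc2OC)C(=O)[C@@H]1CC#C | intermediate
9 | (2R,3S,5E)-5-[(2,5-dimethoxyphenyl)methylidene]-2-(2-oxopropyl)-3-(prop-1-en-2-yl)cyclopentan-1-one | C=C(C)[C@H]1C/C(=C\c2cc(OC)ccc2OC)C(=O)[C@@H]1CC(C)=O | intermediate
10 | lithium aldolate from the C11 enolate of 9 and 3 (both C12 epimers) | C=C(C)[C@H]1C/C(=C\c2cc(OC)ccc2OC)C(=O)[C@@H]1CC(=O)CC([O-])/C(C)=C/[Si](C)(C)C.[Li+] | intermediate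
11 | mesylate of the aldol adduct (both C12 epimers) | C=C(C)[C@H]1C/C(=C\c2cc(OC)ccc2OC)C(=O)[C@@H]1CC(=O)CC(OS(C)(=O)=O)/C(C)=C/[Si](C)(C)C | intermediate
12 | (2R,3S,5E)-5-[(2,5-dimethoxyphenyl)methylidene]-2-[(3E,5E)-5-methyl-2-oxo-6-(trimethylsilyl)hexa-3,5-dien-1-yl]-3-(prop-1-en-2-yl)cyclopentan-1-one | C=C(C)[C@H]1C/C(=C\c2cc(OC)ccc2OC)C(=O)[C@@H]1CC(=O)/C=C/C(C)=C/[Si](C)(C)C | intermediate
13 | (2R,3S,5Z) isomer of 12 (aryl cis to the ring carbonyl) | C=C(C)[C@H]1C/C(=C/c2cc(OC)ccc2OC)C(=O)[C@@H]1CC(=O)/C=C/C(C)=C/[Si](C)(C)C | intermediate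
14 | cycloadduct: bicyclo[3.2.1]octane-3,8-dione fused across C6–C11 to a cyclohexene (C12=C13) with SiMe3 at C15 and 2,5-dimethoxyphenyl at C16; aryl cis to C7, H-11 cis to aryl, SiMe3 trans to aryl | C=C(C)[C@H]1C[C@@]23C(=O)[C@@H]1CC(=O)[C@H]2C=C(C)[C@@H]([Si](C)(C)C)[C@@H]3c1cc(OC)ccc1OC | intermediate
15 | desilylated diketone: as 14 without silicon, C12 = CH2, double bond C13=C15 | C=C(C)[C@H]1C[C@@]23C(=O)[C@@H]1CC(=O)[C@H]2CC(C)=C[C@@H]3c1cc(OC)ccc1OC | intermediate
16 | quinone: as 15 with the aryl group oxidised to a 2-substituted 1,4-benzoquinone | C=C(C)[C@H]1C[C@@]23C(=O)[C@@H]1CC(=O)[C@H]2CC(C)=C[C@@H]3C1=CC(=O)C=CC1=O | intermediate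
17 | CNP0287617.1 | C=C(C)[C@H]1C[C@@]23C(=O)[C@@H]1CC(=O)[C@@]21CC(C)=C[C@@H]3c2c(O)ccc(O)c21 | target

**Step count and risks**

Total step count: 11. Longest linear sequence: 9 steps (steps 3–11, from 4).

Steps most likely to fail:

1. Step 8 (key cycloaddition). What may go wrong: thermal isomerisation of the Z-arylidene double bond before it reacts, which would invert C16, or a cycloaddition too slow to compete with oligomerisation because both π-partners are conjugated to carbonyl groups. The fallback sets out from 12 and returns at 14, and makes the diene electron-rich by a change of oxidation level. Luche reduction (NaBH4, CeCl3·7H2O, MeOH, −78 °C) of the less hindered side-chain dienone of 12 should give the dienyl carbinol F1 (both C10 epimers). Irradiation as in step 7 gives the Z-arylidene carbinol F2. This decatrienone, now with a non-conjugated diene, should cyclise near room temperature to the adduct carbinol F3, and Dess–Martin oxidation of F3 returns to 14.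

2. Step 7 (photoisomerisation). What may go wrong: an unfavourable photostationary state, E/Z scrambling of the dienone unit, or reversion of the Z isomer during purification. The fallback sets out from 6 and returns at 13, and builds the Z geometry by synthesis instead of light. Formylation of 6 at its only α-methylene group (HCO2Et, NaH, THF) gives the hydroxymethylene ketone F4. Triflation of its chelated lithium enolate (LiN(SiMe3)2, then PhNTf2, THF, −78 °C) should give the Z-enol triflate F5 with OTf cis to C=O. Suzuki–Miyaura coupling with 2,5-dimethoxyphenylboronic acid (Pd(PPh3)4, K3PO4, THF, rt), which proceeds with retention, gives the Z-arylidene ketone F6. Gold-catalysed hydration as in step 5 gives the methyl ketone F7. Kinetic aldol addition to 3 gives the β-hydroxy ketone F8, whose mesylate F9 is eliminated with DBU to 13.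

3. Step 11 (closure of ring B). What may go wrong: redox exchange between the product hydroquinone and unreacted quinone, which parks material at the wrong oxidation level, or tautomerisation of the alkylquinone to a quinone methide, which would scramble C16. The fallback sets out from 15 and returns at 17, and forms C11–C22 by oxidative radical cyclisation at the dimethyl ether stage. Mn(OAc)3·2H2O and Cu(OAc)2 in AcOH at 60 °C should oxidise the more substituted enol of 15 to the α-keto radical at C11, which adds to C22 of the dimethoxyarene; oxidative rearomatisation gives the target dimethyl ether F10. (NH4)2Ce(NO3)6 in MeCN/H2O gives the target quinone F11, and Na2S2O4 reduces F11 to 17.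

**Further compounds**

F1 | step 8 | (5E)-arylidene ketone with the side-chain ketone reduced to the dienyl carbinol (C10 epimers) | C=C(C)[C@H]1C/C(=C\c2cc(OC)ccc2OC)C(=O)[C@@H]1CC(O)/C=C/C(C)=C/[Si](C)(C)C
F2 | step 8 | (5Z) isomer of F1 | C=C(C)[C@H]1C/C(=C/c2cc(OC)ccc2OC)C(=O)[C@@H]1CC(O)/C=C/C(C)=C/[Si](C)(C)C
F3 | step 8 | cycloadduct carbinol: 14 with C10 as CH(OH) (C10 epimers) | C=C(C)[C@H]1C[C@@]23C(=O)[C@@H]1CC(O)[C@H]2C=C(C)[C@@H]([Si](C)(C)C)[C@@H]3c1cc(OC)ccc1OC
F4 | step 7 | (2R,3S,5Z)-5-(hydroxymethylidene)-3-(prop-1-en-2-yl)-2-(prop-2-yn-1-yl)cyclopentan-1-one | C=C(C)[C@H]1C/C(=C/O)C(=O)[C@@H]1CC#C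
F5 | step 7 | (Z)-enol triflate of F4 (OTf cis to C=O) | C=C(C)[C@H]1C/C(=C/OS(=O)(=O)C(F)(F)F)C(=O)[C@@H]1CC#C
F6 | step 7 | (2R,3S,5Z)-5-[(2,5-dimethoxyphenyl)methylidene]-3-(prop-1-en-2-yl)-2-(prop-2-yn-1-yl)cyclopentan-1-one | C=C(C)[C@H]1C/C(=C/c2cc(OC)ccc2OC)C(=O)[C@@H]1CC#C
F7 | step 7 | (2R,3S,5Z)-5-[(2,5-dimethoxyphenyl)methylidene]-2-(2-oxopropyl)-3-(prop-1-en-2-yl)cyclopentan-1-one | C=C(C)[C@H]1C/C(=C/c2cc(OC)ccc2OC)C(=O)[C@@H]1CC(C)=O
F8 | step 7 | β-hydroxy ketone from F7 and 3 (C12 epimers) | C=C(C)[C@H]1C/C(=C/c2cc(OC)ccc2OC)C(=O)[C@@H]1CC(=O)CC(O)/C(C)=C/[Si](C)(C)C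
F9 | step 7 | mesylate of F8 | C=C(C)[C@H]1C/C(=C/c2cc(OC)ccc2OC)C(=O)[C@@H]1CC(=O)CC(OS(C)(=O)=O)/C(C)=C/[Si](C)(C)C
F10 | step 11 | dimethyl ether of 17 | C=C(C)[C@H]1C[C@@]23C(=O)[C@@H]1CC(=O)[C@@]21CC(C)=C[C@@H]3c2c(OC)ccc(OC)c21
F11 | step 11 | quinone corresponding to 17 | C=C(C)[C@H]1C[C@@]23C(=O)[C@@H]1CC(=O)[C@@]21CC(C)=C[C@@H]3C2=C1C(=O)C=CC2=O
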